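I may read this flask at any moment up to 2.5 min, so I need the height of the target curve and the time at which it tops.

| flask | starting material | protic impurity | remark | time |
|---|---|---|---|---|
| delta | 0.25 M | 0.013 M | run made earlier |  |
| beta | 0.25 M | 0.050 M | run made earlier |  |
| flask | 0.25 M | 0.0250 M |  | 2.5 min |

| run | time / min | target / % |
|---|---|---|
| delta | 0.333 | 32.6 |
| delta | 0.667 | 45.3 |
| delta | 1.33 | 46.8 |
| delta | 3.00 | 40.3 |
| beta | 0.333 | 29.2 |
| beta | 0.667 | 34.4 |
| beta | 1.33 | 40.4 |
| beta | 3.00 | 32.8 |

(readings scatter by 1 percentage point)

* the moment within 2.5 min at which there is most target
* the amount of target, in percent of the starting material charged, at that time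



I build the flask up one process at a time. With the main step by itself, starting material going first-order to target, the integrated rate gives a single exponential climb towards the whole charge. Now I add the impurity, supposing that each molecule takes one of starting material. It is then the limiting reagent of that loss, and the ceiling drops to the free fraction, one minus impurity over starting material charged, 90.0% in this flask. The rest I lump together: target tops and fades in both runs, so I divide each highest reading by that run's free fraction. The delta run gives 49.4% and the beta run 50.5%, which lie 1.1 percentage points apart against a scatter of 1 point. I take their mean, 49.9%, as the peak yield on the free fraction. Multiplying, I commit to 44.9% for this flask, at about 1.33 min, where both runs show their highest reading.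

The forecast says 44.5% at 1.15 min, on the ground that “More impurity therefore seems to slow formation and reduce yield.” Its height lies below mine and its time earlier.

The flask gives 44.1% at 1.24 min.

    target ⇌ isomer of the product A (K = 0.130, k = 0.310 s⁻¹)
    starting material ⇌ target (K = 5.70, k = 0.0330 s⁻¹)
    target → over-reaction product B (k = 7.50 × 10⁻⁶ s⁻¹)
    starting material + protic impurity → quenched substrate (k = 6.10 L mol⁻¹ s⁻¹)
    isomer of the product A ⇌ isomer of the product B (K = 2.90, k = 0.0440 s⁻¹)
    target → over-reaction product A (k = 0.00330 s⁻¹)
    isomer of the product B ⇌ starting material (k = 0.0110 s⁻¹)

At the start of this flask, starting material goes to target by the forward step at the smaller rate, 0.22 of the rate at which it goes with protic impurity to quenched substrate. By 0.250 min this flask holds protic impurity at 0% of its charge and quenched substrate at 10.0% of the starting material charged, which matches one minus the free fraction, 10.0%. In a neighbour flask with 0.10 M of starting material, the free fraction is 75.0%, which gives a peak of 37.4%. The computed neighbour flask tops at 36.8%, and at 2.50 min it holds quenched substrate at 25.0%.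

Readings and results stem from a simulated flask for an exercise; the scatter is artificial.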